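The route rests on cutting the bond between the benzylic carbon C1 of the icosan-5-one chain and the ring carbon of the catechol that lies para to one oxygen. The key step exploits the 1,5-relationship between C1 and the ketone carbon C5: C1 to C5 are taken from a cyclopentane ring in which C1 and C5 are still bonded. Alkoxy-radical β-scission of 1-pentadecylcyclopentan-1-ol opens this ring, unveils the ketone and leaves a primary radical at C1, which nickel joins to 4-bromoveratrole in the same operation. The precursor is a tertiary cyclopentanol made in one step from cyclopentanone; demethylation then gives the achiral target.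

Key step: step 2

Step 1
Reactants: 1 1-bromopentadecane; 2 cyclopentanone
Product: 4 1-pentadecylcyclopentan-1-ol, via pentadecylmagnesium bromide 3 (not isolated)
Conditions: Mg, I2 (cat.), THF, reflux; then 2, THF, 0 °C to rt; aq. NH4Cl
Reagents that add atoms: none
Why: Grignard formation followed by 1,2-addition of the primary alkylmagnesium bromide to the unhindered ketone should give the tertiary alcohol, and no stereocentre arises because the two ring carbons beside the carbinol carbon are equivalent.

Step 2
Reactants: 4 1-pentadecylcyclopentan-1-ol; 5 4-bromo-1,2-dimethoxybenzene (4-bromoveratrole)
Product: 6 1-(3,4-dimethoxyphenyl)icosan-5-one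
Conditions: CeCl3 (10 mol %), n-Bu4N benzoate (30 mol %), NiBr2·glyme (10 mol %), 4,4'-di-tert-butyl-2,2'-bipyridine (12 mol %), 2,4,6-collidine (1.5 equiv), MeCN/PhCF3, 400 nm LEDs, 25 °C, argon
Reagents that add atoms: none
Why: Trivalent cerium binds 4 as its alkoxide, the aryl trivalent nickel species formed from monovalent nickel and 5 oxidises it to the tetravalent cerium alkoxide, and 400 nm light homolyses the Ce–O bond by ligand-to-metal charge transfer to give the 1-pentadecylcyclopentyloxy radical. β-Scission of a ring C1–C2 bond then unveils the C5 ketone and a primary 5-oxoicosyl radical, which the aryl divalent nickel bromide captures; reductive elimination from trivalent nickel forms the CH2–aryl bond and returns monovalent nickel. The closest known reaction type is the photocatalytic ring-opening arylation of tertiary cycloalkanols with aryl bromides under nickel co-catalysis (alkoxy-radical β-scission joined to cross-coupling), of which the cerium/nickel dehydroxymethylative arylation of alcohols is the open-chain relative. No ring is closed (one is opened) and no stereocentre is formed. The step needs scission of a ring bond in preference to the exocyclic bond to the pentadecyl group and to 1,5-hydrogen transfer from the chain: both scissions give primary radicals, but ring cleavage is favoured twofold statistically and by relief of the eclipsing strain of the cyclopentane, and a polar medium favours scission over hydrogen transfer. The arene carbon that is joined is fixed by the position of bromine in 5, para to one methoxy group and meta to the other.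

Step 3
Reactants: 6 1-(3,4-dimethoxyphenyl)icosan-5-one
Product: 7 1-(3,4-dihydroxyphenyl)icosan-5-one
Conditions: BBr3 (excess), CH2Cl2, −78 °C to 0 °C; then H2O
Reagents that add atoms: none
Why: BBr3 demethylation of the aryl methyl ethers (boron binds each ether oxygen and bromide attacks the methyl carbon by SN2) should free the catechol, while the dialkyl ketone forms only a reversible boron adduct that water releases at work-up.

Compound list
1 | 1-bromopentadecane | CCCCCCCCCCCCCCCBr | starting material
2 | cyclopentanone | O=C1CCCC1 | starting material
3 | pentadecylmagnesium bromide | CCCCCCCCCCCCCCC[Mg]Br | intermediate (not isolated)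
4 | 1-pentadecylcyclopentan-1-ol | CCCCCCCCCCCCCCCC1(O)CCCC1 | intermediate
5 | 4-bromo-1,2-dimethoxybenzene | COc1ccc(Br)cc1OC | starting material
6 | 1-(3,4-dimethoxyphenyl)icosan-5-one | CCCCCCCCCCCCCCCC(=O)CCCCc1ccc(OC)c(OC)c1 | intermediate
7 | 1-(3,4-dihydroxyphenyl)icosan-5-one | CCCCCCCCCCCCCCCC(=O)CCCCc1ccc(O)c(O)c1 | target

Total step count: 3
Longest linear sequence: 3 steps (1 → 4 → 6 → 7)

Steps most likely to fail

Step 2 (key step). Oxidative addition of the electron-rich aryl bromide to nickel may be slow, so the 5-oxoicosyl radical could be lost to reduction or dimerisation. The cerium and nickel cycles may also fail to exchange electrons efficiently. Exocyclic scission or 1,5-hydrogen transfer in the alkoxy radical may divert material. The fallback separates ring opening from arylation and sets out from 4. Alkoxy-radical fragmentation of 4 through its hypoiodite (PhI(OAc)2, I2, CH2Cl2, visible light, rt) should give 1-iodoicosan-5-one F1. Nickel-catalysed reductive cross-electrophile coupling of F1 with 5 (NiI2 cat., 4,4'-di-tert-butyl-2,2'-bipyridine, NaI cat., Zn, N,N'-dimethylpropyleneurea, 60 °C) should then form the same CH2–aryl bond. This coupling tolerates the ketone, and the fallback comes back to the route at 6.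

Step 3. Ether cleavage may stop at the monomethyl ether. The boron-activated ketone may undergo aldol-type self-condensation. The free catechol may oxidise to the ortho-quinone during work-up. The fallback changes the protecting group so that no Lewis acid is needed, and sets out from 4. Compound 4 is coupled under the conditions of step 2 with purchased 1,2-bis(benzyloxy)-4-bromobenzene F2 in place of 5, which should give 1-[3,4-bis(benzyloxy)phenyl]icosan-5-one F3. Hydrogenolysis of F3 (H2, Pd/C, EtOAc, rt) leaves the dialkyl ketone untouched, and the fallback comes back to the route at 7.

Step 1. The basic Grignard reagent may enolise cyclopentanone instead of adding to it, and Wurtz homocoupling may consume the bromide during Grignard formation. The fallback builds the carbinol ring from the ester side; it sets out from purchased materials and from no numbered compound. Purchased 1,4-dibromobutane F5 and Mg in THF give butane-1,4-diylbis(magnesium bromide) F6. Double addition of F6 to purchased methyl hexadecanoate F4 (THF, 0 °C to rt; aq. NH4Cl) closes the cyclopentanol, and the fallback comes back to the route at 4.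

Further compounds
F1 | step 2 | 1-iodoicosan-5-one | CCCCCCCCCCCCCCCC(=O)CCCCI
F2 | step 3 | 1,2-bis(benzyloxy)-4-bromobenzene | Brc1ccc(OCc2ccccc2)c(OCc2ccccc2)c1
F3 | step 3 | 1-[3,4-bis(benzyloxy)phenyl]icosan-5-one | CCCCCCCCCCCCCCCC(=O)CCCCc1ccc(OCc2ccccc2)c(OCc2ccccc2)c1
F4 | step 1 | methyl hexadecanoate | CCCCCCCCCCCCCCCC(=O)OC
F5 | step 1 | 1,4-dibromobutane | BrCCCCBr
F6 | step 1 | butane-1,4-diylbis(magnesium bromide) | Br[Mg]CCCC[Mg]Br
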